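**Minutes of the meeting on the flask**

The meeting had one question before it, the left-handed product of one flask at 3 times, and the chair read it out with the recipes and the earlier runs.

common to all: catalyst 1 mol% (in portions, 3)
- red: left-handed substrate 14 mM; right-handed substrate 14 mM; solid reagent 1.2 equiv; run made earlier; portions every 25 min
- ochre: left-handed substrate 32 mM; right-handed substrate 32 mM; solid reagent 1.2 equiv; run made earlier; portions every 25 min
- flask: left-handed substrate 21 mM; right-handed substrate 21 mM; solid reagent 1.20 equiv; the portions of catalyst follow each other after 25 min, the first at the start; time 2.5 h

- red (time / h: left-handed product / %, left-handed substrate / %): 0.500: 1, 52; 1.00: 2, 48; 1.50: 3, 40; 2.00: 12, 42; 2.50: 11, 39; 3.00: 14, 36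
- ochre (time / h: left-handed product / %, left-handed substrate / %): 0.200: 0, 48; 0.667: 4, 47; 1.00: 4, 45; 1.50: 9, 44; 2.50: 20, 36; 3.00: 20, 30

(standard deviation of a reading: 2 percentage points)

- catalyst is single-handed; left-handed substrate and right-handed substrate are mirror images of each other, charged as a racemate, each of them at the stated concentration
- solid, in amounts per volume of the solution: solid reagent
- at the start none of the solid reagent is in solution

1. amount of left-handed product in percent of the left-handed substrate and right-handed substrate together charged, at 15 min, 50 min and 2.5 h

The secretary, who writes these minutes, argued that the flask charge of 21 mM lies above the red charge and below the ochre charge, so the last figure asked is an interpolation on logarithms. He took the fraction of the two substrates converted to left-handed product at 2.50 h as the mean of the product reading and the loss of left-handed substrate. That gave 11.0% for red and 17.0% for ochre, each mean with a scatter of 1.4 percentage points.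

He then defined the charge exponent, the decades of fraction converted gained per decade of charge (the apparent order, less one), and read 0.527. Carried from red to the flask, it gave him 13.6% at 2.5 h. He committed to no early figure, since the red reading at 1.00 h is 2% against a scatter of 2 points.

The forecaster reported that “Percent conversion rises with concentration, but less than proportionally”, put the exponent at about 0.4, which differs from the secretary's, and gave 0.5%, 2.5% and 13.5%.

**What the flask gave**

The flask gave 0.149%, 2.14% and 14.3%, so the forecast held.

    partner + catalyst + left-handed substrate → catalyst + left-handed product (k = 1800 L² mol⁻² min⁻¹)
    partner + catalyst + right-handed substrate → catalyst + right-handed product (k = 820 L² mol⁻² min⁻¹)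
    solid reagent ⇌ partner, rate k3*(cs3 - [partner]) while solid is left; crystals form when [partner] > cs3 (solubility = 13.0 mM, k = 0.0180 min⁻¹)

Carried from the flask's 14.3% at 2.5 h up to the ochre charge, the charge exponent gives 17.9%, beside the ochre mean of 17.0%. The flask also holds partner, dissolved from the solid reagent. At 2.50 h the flask makes partner 1.12 times as fast as it uses it up, each step taken net. Partner then stands at 40.1% of the left-handed charge, below the solubility of 61.9% on the same scale, with 30.9% of the solid reagent still undissolved.

(The readings come from a simulation from invented constants; the scatter is artificial.)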